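## Retrosynthetic overview

1. Ring numbering used throughout: N1, C2, C3 (decyl), C4, C5 (decanoyl), C6. Building blocks: undecan-2-one 1 → dimethylaminoenone 2 → NH2-enaminone 3 (N1, C6, C5 and the decanoyl chain); acrolein 4 (C4, C3, C2); decanal 5 (all ten carbons of the decyl chain).
2. Key disconnection: the exocyclic bond decyl C1–ring C3. In the forward sense, enamine carbon C3 of the NH-1,4-dihydropyridine 6 condenses with the carbonyl carbon of 5 to give the 3-decylidene-3,4-dihydropyridine 7. A hydrogen shift from C4 to the side chain then gives pyridine 8, so the dihydro ring itself reduces the aldehyde carbon and no oxidant, reductant or protecting group is needed.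
3. Enabling feature: C3 lies β to N1 and carries a CH2, so it is the nucleophilic carbon of the enamine N1–C2=C3 in the dihydro ring. The decanoyl group on C5 makes N1–C6=C5–C=O a vinylogous amide, which stabilises the dihydro ring and leaves C5 without hydrogen; only C3 can condense and then aromatise.
4. Ring formation: the single ring is built inside the key step from 3 and 4, C4–C5 first (Michael addition), then N1–C2 (condensation). It is aromatised last, after the side-chain bond has formed. The sequence follows the logic of the Chichibabin aldehyde–ammonia synthesis of alkylpyridines, made directed.

Key step: step 3

Remark on the chemistry: the target has no stereocentre. The only stereo-elements on the route are the alkene geometries of 2, 3 and 7, and none survives in 8. In the systematic names of 6 and 7 the acyl-bearing ring carbon has locant 3; it is C5 in the numbering above.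

## Route

Step 1
Reactants: 1 undecan-2-one (2-undecanone)
Product: 2 (E)-1-(dimethylamino)dodec-1-en-3-one
Conditions: DMF-DMA (3 eq), neat, 110 °C, MeOH distilled off
Reagents that add atoms: N,N-dimethylformamide dimethyl acetal, COC(OC)N(C)C
Why: Aminomethylenation of a methyl ketone with an amide acetal (enaminone formation) should occur at the less hindered methyl group and give the push-pull alkene as the E isomer.

Step 2
Reactants: 2 (E)-1-(dimethylamino)dodec-1-en-3-one
Product: 3 (Z)-1-aminododec-1-en-3-one
Conditions: NH4OAc (5 eq), EtOH, 60 °C; extractive work-up, used at once
Reagents that add atoms: ammonium acetate, CC(=O)[O-].[NH4+]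
Why: Transamination of a tertiary enaminone by conjugate addition–elimination of ammonia at C1 should give the primary enaminone, held as the Z isomer by the N–H···O=C hydrogen bond.

Step 3
Reactants: 3 (Z)-1-aminododec-1-en-3-one, 4 acrolein (prop-2-enal), 5 decanal
Product: 8 1-(5-decylpyridin-3-yl)decan-1-one, via 1-(1,4-dihydropyridin-3-yl)decan-1-one 6 (not isolated), via 1-(5-decylidene-4,5-dihydropyridin-3-yl)decan-1-one 7 (not isolated)
Conditions: 4 (1.0 eq, added over 1 h), PhCO2H (0.2 eq), degassed MeCN, 0 °C to rt, Ar; then 5 (2 eq), 4 Å MS, 70 °C; then DBU (0.5 eq), 70 °C
Reagents that add atoms: none
Why: Proposed new method: the α-carbon of enaminone 3 should add to acrolein (Michael addition, C4–C5) and the NH2 group should then close the ring on the tethered aldehyde by 6-exo-trig addition and loss of water (N1–C2), the Hantzsch-type [3+3] route to the NH-1,4-dihydropyridine 6; its enamine carbon C3 should add to acid-activated decanal, loss of water (aldehyde oxygen with N1–H and C3–H) should give 7, and DBU should move one C4 hydrogen to the exocyclic carbon through the 3-pyridylmethyl anion, which makes the ring aromatic and the alkylidene the decyl CH2. The closest known reaction types are the Chichibabin aldehyde–ammonia pyridine synthesis and the Rügheimer–Burrows reaction, in which a partly reduced pyridine ring condenses with an aldehyde at the carbon β to nitrogen and aromatises by hydrogen shift, and the fluoride-promoted condensation of N-silyl-1,4-dihydropyridines with aldehydes to 3-alkylpyridines; new is the directed crossed version on an NH 3-acyl-1,4-dihydropyridine generated in the same flask, with an enolisable aldehyde. The ring is closed at the heteroatom (N1–C2) after the intermolecular C4–C5 bond; no stereocentre is formed, and the alkene geometry of 7 is of no consequence because it is lost on aromatisation. The step needs site selectivity for C3, which the substrate secures because C5 bears the acyl group and has no hydrogen, so that only attack at C3 can end in an aromatic ring while every other addition stays reversible. It also needs C–C bond formation to outrun hydride transfer from C4 and self-aldolisation of 5, for which air is excluded, 5 is used in excess and water is removed; aromatisation is the irreversible last event that drains the preceding equilibria.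

## Compound list

1 | undecan-2-one (2-undecanone) | CCCCCCCCCC(C)=O | starting material
2 | (E)-1-(dimethylamino)dodec-1-en-3-one | CCCCCCCCCC(=O)/C=C/N(C)C | intermediate
3 | (Z)-1-aminododec-1-en-3-one | CCCCCCCCCC(=O)/C=C\N | intermediate
4 | acrolein (prop-2-enal) | C=CC=O | starting material
5 | decanal | CCCCCCCCCC=O | starting material
6 | 1-(1,4-dihydropyridin-3-yl)decan-1-one (NH-1,4-dihydropyridine, not isolated) | CCCCCCCCCC(=O)C1=CNC=CC1 | intermediate
7 | 1-(5-decylidene-4,5-dihydropyridin-3-yl)decan-1-one (exocyclic alkene geometry not controlled, not isolated) | CCCCCCCCCC=C1C=NC=C(C(=O)CCCCCCCCC)C1 | intermediate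
8 | 1-(5-decylpyridin-3-yl)decan-1-one | CCCCCCCCCCc1cncc(C(=O)CCCCCCCCC)c1 | target

## Step count and risks

Total step count: 3. Longest linear sequence: 3 steps (1 → 2 → 3 → 8).

Steps most likely to fail, riskiest first:

Step 3 (proposed new method). The dihydropyridine may act as a hydride donor instead of a carbon nucleophile, passing hydride from C4 to the protonated alkylidene intermediate or to traces of oxygen; this would give disproportionation and oxidation to the unalkylated acylpyridine. Decanal may also condense with itself, and the final hydrogen shift may stall. The fallback uses known chemistry and makes the same C–C bond by cross-coupling. It sets out from 3: condensation with 2-bromomalonaldehyde (AcOH, EtOH, 80 °C; enaminone–malonaldehyde pyridine annulation) should give 1-(5-bromopyridin-3-yl)decan-1-one F1. Separately, dec-1-ene is hydroborated with 9-BBN-H (THF, rt) to 9-decyl-9-borabicyclo[3.3.1]nonane F2. B-alkyl Suzuki–Miyaura coupling of F1 with F2 (PdCl2(dppf), K3PO4, THF/H2O, 65 °C) should then give 8, where the fallback comes back to the route.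

Step 2. The primary enaminone may condense with itself during concentration (one molecule as carbon nucleophile, a second as electrophile), or the amine exchange may stay incomplete. The fallback reverses the order of bond formation so that the NH2-enaminone is never handled. It sets out from 2: Michael addition of its α-carbon to 4 (AcOH cat., MeCN, rt) should give 4-[(dimethylamino)methylidene]-5-oxotetradecanal F3. NH4OAc (EtOH, rt to 50 °C) should then exchange dimethylamine for ammonia and close the ring to 6 in the flask, where the fallback comes back to the route and 5 is added as in step 3.

Step 1. Aminomethylenation may occur at the C3 methylene instead of the methyl group, and an unactivated dialkyl ketone may convert slowly. The fallback is a directed Claisen formylation. It sets out from 1: the kinetic lithium enolate (LDA, THF, −78 °C; deprotonation at CH3) is trapped with ethyl formate to give (Z)-1-hydroxydodec-1-en-3-one F4, the enol form of 3-oxododecanal. With NH4OAc (EtOH, rt) this should condense at the formyl carbon to give 3, where the fallback comes back to the route; steps 1 and 2 are both bypassed.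

## Further compounds

F1 | step 3 | 1-(5-bromopyridin-3-yl)decan-1-one | CCCCCCCCCC(=O)c1cncc(Br)c1
F2 | step 3 | 9-decyl-9-borabicyclo[3.3.1]nonane | CCCCCCCCCCB1C2CCCC1CCC2
F3 | step 2 | 4-[(dimethylamino)methylidene]-5-oxotetradecanal | CCCCCCCCCC(=O)C(CCC=O)=CN(C)C
F4 | step 1 | (Z)-1-hydroxydodec-1-en-3-one | CCCCCCCCCC(=O)/C=C\O
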